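**Retrosynthetic overview**

1. Enabling feature: in the hydroquinone ring D, the hydroxyl oxygen ortho to the bridge and the bridge carbon bonded to ring C are separated by two ring-D carbons and the benzylic CH2 (O–C(ar)–C(ar)–CH2–CH2). Ring D plus its bridge is therefore a ring-opened 5-oxygenated benzofuran, and the furan C2–O bond is a latent electrophile.
2. Key disconnection: the bond between ring C (the carbon para to its OH) and the adjacent bridge carbon. It is made by nickel-catalysed ring-opening arylation of commercial 5-methoxybenzofuran with the ring-C arylmagnesium bromide, which forms the C–C bond, delivers the two-carbon bridge and frees the ortho OH of ring D in one operation.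
3. The ring C–O–ring B diaryl ether comes from an SNAr reaction (5-bromo-2-methoxyphenol + 4-fluorobenzaldehyde), and the ring A–ring B bridge from a Horner–Wadsworth–Emmons olefination.
4. No carbocycle is built: the four benzene rings are bought and joined in the order C–B, then A, then D. The only ring event is the opening of the furan ring in the key step. One hydrogenation saturates both bridges and BBr3 frees the phenols.

Key step: step 3

Remark: the target has no stereocentre. The alkene geometries given for 5, 7 and 8 are the expected ones and are erased by the hydrogenation in step 4.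

**Route**

Step 1
Reactants: 1 5-bromo-2-methoxyphenol; 2 4-fluorobenzaldehyde
Product: 3 4-(5-bromo-2-methoxyphenoxy)benzaldehyde
Conditions: K2CO3, DMF, 120 °C
Reagents that add atoms: none
Why: Nucleophilic aromatic substitution (addition–elimination) of the phenoxide of 1 on the para-formyl-activated fluoride of 2 should give the diaryl ether, while the unactivated aryl bromide is inert without a metal catalyst.

Step 2
Reactants: 3 4-(5-bromo-2-methoxyphenoxy)benzaldehyde; 4 diethyl (3-methoxybenzyl)phosphonate
Product: 5 4-bromo-1-methoxy-2-{4-[(E)-2-(3-methoxyphenyl)ethenyl]phenoxy}benzene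
Conditions: KOtBu, THF, 0 °C to rt
Reagents that add atoms: none
Why: Horner–Wadsworth–Emmons olefination of an aromatic aldehyde with a benzylic phosphonate anion should give the E-stilbene, and the aryl bromide, diaryl ether and methyl ethers are stable to the base.

Step 3
Reactants: 5 4-bromo-1-methoxy-2-{4-[(E)-2-(3-methoxyphenyl)ethenyl]phenoxy}benzene; 6 5-methoxybenzofuran
Product: 8 4-methoxy-2-[(Z)-2-(4-methoxy-3-{4-[(E)-2-(3-methoxyphenyl)ethenyl]phenoxy}phenyl)ethenyl]phenol, via arylmagnesium bromide 7 (not isolated)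
Conditions: Mg (I2 cat.), THF, 65 °C; then 6 (1.2 equiv), NiCl2(PPh3)2 (5 mol %), PhMe, 80 °C; aq NH4Cl
Reagents that add atoms: magnesium, [Mg] (held in 7 only; no atom of it stays in 8)
Why: Bromide 5 gives arylmagnesium bromide 7, and Ni(0) (formed from the Ni(II) salt by 7) binds the furan C2=C3 bond of 6, inserts into its enol-ether C2–O bond to give a six-membered (Z)-alkenyl nickel aryloxide, takes up the aryl group of 7 by transmetalation (the phenoxide leaving as its magnesium salt) and reductively eliminates the new aryl–vinyl bond with retention. The closest known reaction type is the nickel-catalysed Kumada-type ring-opening cross-coupling of benzofurans and other enol ethers with Grignard reagents by C(sp2)–O cleavage, which gives (Z)-2-hydroxystilbenes from benzofurans and arylmagnesium halides. No ring is closed (the furan ring is opened) and no stereocentre is formed; the Z geometry follows from retention at the alkenyl nickel and is erased in step 4. The step needs insertion into the vinylic C2–O bond and not into the aryl C7a–O bond, the three ArO–Me bonds or the diaryl ether: π-coordination at C2=C3 directs nickel to C2–O, and unactivated anisole-type C–O bonds need stronger donor ligands and higher temperature than a triphenylphosphine catalyst at 80 °C provides. The E-stilbene unit of 7 should act only as a labile ligand for Ni(0), because an aryl Grignard reagent has no β-hydrogen from which a nickel hydride could form.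

Step 4
Reactants: 8 4-methoxy-2-[(Z)-2-(4-methoxy-3-{4-[(E)-2-(3-methoxyphenyl)ethenyl]phenoxy}phenyl)ethenyl]phenol
Product: 9 4-methoxy-2-[2-(4-methoxy-3-{4-[2-(3-methoxyphenyl)ethyl]phenoxy}phenyl)ethyl]phenol
Conditions: H2 (1 atm), 10% Pd/C, EtOAc–MeOH, rt
Reagents that add atoms: none
Why: Heterogeneous catalytic hydrogenation should saturate both stilbene double bonds, while the phenol, the aryl methyl ethers and the diaryl ether (no benzylic C–O bond present) are untouched.

Step 5
Reactants: 9 4-methoxy-2-[2-(4-methoxy-3-{4-[2-(3-methoxyphenyl)ethyl]phenoxy}phenyl)ethyl]phenol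
Product: 10 2-[2-(4-hydroxy-3-{4-[2-(3-hydroxyphenyl)ethyl]phenoxy}phenyl)ethyl]benzene-1,4-diol
Conditions: BBr3 (6 equiv), CH2Cl2, −78 °C to rt; then degassed H2O (aq Na2S2O4)
Reagents that add atoms: none
Why: Lewis-acid-mediated aryl methyl ether cleavage (BBr3 complexation, then bromide attack at methyl) should free the three phenols, whereas the diaryl ether has no sp3 carbon for bromide attack and survives.

**Compound list**

1 | 5-bromo-2-methoxyphenol | COc1ccc(Br)cc1O | starting material
2 | 4-fluorobenzaldehyde | O=Cc1ccc(F)cc1 | starting material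
3 | 4-(5-bromo-2-methoxyphenoxy)benzaldehyde | COc1ccc(Br)cc1Oc1ccc(C=O)cc1 | intermediate
4 | diethyl (3-methoxybenzyl)phosphonate | CCOP(=O)(Cc1cccc(OC)c1)OCC | starting material
5 | 4-bromo-1-methoxy-2-{4-[(E)-2-(3-methoxyphenyl)ethenyl]phenoxy}benzene | COc1cccc(/C=C/c2ccc(Oc3cc(Br)ccc3OC)cc2)c1 | intermediate
6 | 5-methoxybenzofuran | COc1ccc2occc2c1 | starting material
7 | (4-methoxy-3-{4-[(E)-2-(3-methoxyphenyl)ethenyl]phenoxy}phenyl)magnesium bromide | COc1cccc(/C=C/c2ccc(Oc3cc([Mg]Br)ccc3OC)cc2)c1 | intermediate
8 | 4-methoxy-2-[(Z)-2-(4-methoxy-3-{4-[(E)-2-(3-methoxyphenyl)ethenyl]phenoxy}phenyl)ethenyl]phenol | COc1cccc(/C=C/c2ccc(Oc3cc(/C=C\c4cc(OC)ccc4O)ccc3OC)cc2)c1 | intermediate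
9 | 4-methoxy-2-[2-(4-methoxy-3-{4-[2-(3-methoxyphenyl)ethyl]phenoxy}phenyl)ethyl]phenol | COc1cccc(CCc2ccc(Oc3cc(CCc4cc(OC)ccc4O)ccc3OC)cc2)c1 | intermediate
10 | 2-[2-(4-hydroxy-3-{4-[2-(3-hydroxyphenyl)ethyl]phenoxy}phenyl)ethyl]benzene-1,4-diol | Oc1cccc(CCc2ccc(Oc3cc(CCc4cc(O)ccc4O)ccc3O)cc2)c1 | target

**Step count and risks**

Total step count: 5. Longest linear sequence: 5 steps (1 → 3 → 5 → 8 → 9 → 10).

Steps most likely to fail:

Step 3. Nickel insertion into the C2–O bond of the electron-rich 5-methoxybenzofuran may be slow, so that homocoupling of the Grignard reagent, attack on aryl methyl ether bonds or catalyst sequestration by the stilbene takes over. The fallback sets out from 5 and comes back to the route at 10. Commercial 2,5-dimethoxybenzaldehyde is methylenated (Ph3PCH3Br, KOtBu, THF) to 2,5-dimethoxystyrene F1. A Mizoroki–Heck reaction of 5 with F1 (Pd(OAc)2, P(o-tol)3, K2CO3, DMF, 120 °C) forms the same ring C–bridge bond and should give 1,4-dimethoxy-2-[(E)-2-(4-methoxy-3-{4-[(E)-2-(3-methoxyphenyl)ethenyl]phenoxy}phenyl)ethenyl]benzene F2. Hydrogenation (H2, Pd/C, EtOAc–MeOH) should give 1,4-dimethoxy-2-[2-(4-methoxy-3-{4-[2-(3-methoxyphenyl)ethyl]phenoxy}phenyl)ethyl]benzene F3, and BBr3 (CH2Cl2, −78 °C to rt, four ether cleavages) leads to 10.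

Step 5. Cleavage of the hindered ring-C methyl ether next to the aryloxy group may stay incomplete, and the freed hydroquinone may be oxidised to the quinone under the Lewis-acidic conditions and work-up. The fallback sets out from 5 and comes back to the route at 10; it moves the demethylation to a stage without a hydroquinone and carries the phenols as acid-labile acetals.
- BBr3 on 5 should give 4-bromo-2-{4-[(E)-2-(3-hydroxyphenyl)ethenyl]phenoxy}phenol F4.
- MOMCl and iPr2NEt (CH2Cl2) should give 4-bromo-1-(methoxymethoxy)-2-(4-{(E)-2-[3-(methoxymethoxy)phenyl]ethenyl}phenoxy)benzene F5.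
- Commercial 5-hydroxybenzofuran is protected in the same way as 5-(methoxymethoxy)benzofuran F6.
- The Grignard reagent of F5 and F6 under the conditions of step 3 should give 4-(methoxymethoxy)-2-{(Z)-2-[4-(methoxymethoxy)-3-(4-{(E)-2-[3-(methoxymethoxy)phenyl]ethenyl}phenoxy)phenyl]ethenyl}phenol F7.
- Hydrogenation as in step 4 should give 4-(methoxymethoxy)-2-{2-[4-(methoxymethoxy)-3-(4-{2-[3-(methoxymethoxy)phenyl]ethyl}phenoxy)phenyl]ethyl}phenol F8.
- Dilute HCl in MeOH at rt under argon removes the three acetals to give 10.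

Step 1. Substitution by the weakly nucleophilic ortho-methoxy phenoxide may be slow, so that base-induced degradation of the aldehyde at the temperature required competes. The fallback sets out from 1 and comes back to the route at 3. A Chan–Lam oxidative O-arylation of 1 with commercial 4-formylphenylboronic acid (Cu(OAc)2, pyridine, 4 Å MS, CH2Cl2, air, rt) replaces the SNAr reaction with a copper-mediated coupling at room temperature. It gives 3 directly and tolerates the aryl bromide.

**Further compounds**

F1 | step 3 | 2,5-dimethoxystyrene | C=Cc1cc(OC)ccc1OC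
F2 | step 3 | 1,4-dimethoxy-2-[(E)-2-(4-methoxy-3-{4-[(E)-2-(3-methoxyphenyl)ethenyl]phenoxy}phenyl)ethenyl]benzene | COc1cccc(/C=C/c2ccc(Oc3cc(/C=C/c4cc(OC)ccc4OC)ccc3OC)cc2)c1
F3 | step 3 | 1,4-dimethoxy-2-[2-(4-methoxy-3-{4-[2-(3-methoxyphenyl)ethyl]phenoxy}phenyl)ethyl]benzene | COc1cccc(CCc2ccc(Oc3cc(CCc4cc(OC)ccc4OC)ccc3OC)cc2)c1
F4 | step 5 | 4-bromo-2-{4-[(E)-2-(3-hydroxyphenyl)ethenyl]phenoxy}phenol | Oc1cccc(/C=C/c2ccc(Oc3cc(Br)ccc3O)cc2)c1
F5 | step 5 | 4-bromo-1-(methoxymethoxy)-2-(4-{(E)-2-[3-(methoxymethoxy)phenyl]ethenyl}phenoxy)benzene | COCOc1cccc(/C=C/c2ccc(Oc3cc(Br)ccc3OCOC)cc2)c1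
F6 | step 5 | 5-(methoxymethoxy)benzofuran | COCOc1ccc2occc2c1
F7 | step 5 | 4-(methoxymethoxy)-2-{(Z)-2-[4-(methoxymethoxy)-3-(4-{(E)-2-[3-(methoxymethoxy)phenyl]ethenyl}phenoxy)phenyl]ethenyl}phenol | COCOc1cccc(/C=C/c2ccc(Oc3cc(/C=C\c4cc(OCOC)ccc4O)ccc3OCOC)cc2)c1
F8 | step 5 | 4-(methoxymethoxy)-2-{2-[4-(methoxymethoxy)-3-(4-{2-[3-(methoxymethoxy)phenyl]ethyl}phenoxy)phenyl]ethyl}phenol | COCOc1cccc(CCc2ccc(Oc3cc(CCc4cc(OCOC)ccc4O)ccc3OCOC)cc2)c1
F0 | step 1 | none | none
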